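The route rests on disconnecting the acyloin of ring B, the cyclohexanone ring: the bond between its ketone carbon C8 and the neighbouring tertiary carbinol carbon C9 (bearing CH2Cl). An N-heterocyclic-carbene-catalysed intramolecular crossed benzoin reaction forms this bond, closes ring B and sets C9 in one operation. Its precursor is a keto-aldehyde: an acetaldehyde arm and a 4-chloro-3-oxobutyl arm on the quaternary carbon C6 of a preformed ring A that carries the methylidene and a regiodefined enol ether. C6 is set by palladium-catalysed decarboxylative asymmetric allylation. Only after ring closure, with trigonal C8 beside the spiro centre locking ring A, are the bromine (C2) and the carbinol (C3) installed.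

Key step: step 11

Numbering of the target (spiro[5.5]undecane): ring A is C1 (CMe2), C2 (CHBr), C3 (CHOH), C4 (CH2), C5 (C=CH2), C6 (spiro carbon); ring B is C6, C7 (CH2), C8 (C=O), C9 (C(OH)CH2Cl), C10 and C11 (CH2).

Assumption: the sense of induction of the (S)-phosphinooxazoline palladium catalyst (step 3) and of the aminoindanol-derived triazolium (step 11) is taken from the usual models for these catalyst families; the mirror-image catalyst is meant if a model proves inverted.

Step 1
Reactants: 1 3-ethoxy-5,5-dimethylcyclohex-2-en-1-one; 2 tert-butyl(2-iodoethoxy)dimethylsilane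
Product: 4 rac-6-[2-(tert-butyldimethylsilyloxy)ethyl]-3-ethoxy-5,5-dimethylcyclohex-2-en-1-one, via lithium enolate 3 (not isolated)
Conditions: LiN(i-Pr)2, THF, −78 °C; then 2, DMPU, −78 °C to rt
Reagents that add atoms: none
Why: Stork–Danheiser alkylation: the kinetic α′-enolate of the vinylogous ester is alkylated by the primary iodide next to the gem-dimethyl carbon, and the new center is racemic and is erased in step 2.

Step 2
Reactants: 4 rac-6-[2-(tert-butyldimethylsilyloxy)ethyl]-3-ethoxy-5,5-dimethylcyclohex-2-en-1-one; 5 allyl chloroformate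
Product: 7 allyl 2-[2-(tert-butyldimethylsilyloxy)ethyl]-5-ethoxy-3,3-dimethylcyclohexa-1,5-dien-1-yl carbonate, via lithium enolate 6 (not isolated)
Conditions: LiN(i-Pr)2, TMEDA, THF, −78 °C; then 5, −78 to 0 °C
Reagents that add atoms: none
Why: O-acylation of a hindered, fully substituted enolate by a chloroformate should give the allyl enol carbonate, because C-acylation next to the gem-dimethyl carbon is sterically disfavoured.

Step 3
Reactants: 7 allyl 2-[2-(tert-butyldimethylsilyloxy)ethyl]-5-ethoxy-3,3-dimethylcyclohexa-1,5-dien-1-yl carbonate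
Product: 8 (6S)-6-allyl-6-[2-(tert-butyldimethylsilyloxy)ethyl]-3-ethoxy-5,5-dimethylcyclohex-2-en-1-one
Conditions: Pd2(dba)3 (2.5 mol %), (S)-2-[2-[bis(4-(trifluoromethyl)phenyl)phosphanyl]-5-(trifluoromethyl)phenyl]-4-tert-butyl-4,5-dihydro-1,3-oxazole (6 mol %), toluene, 25–40 °C
Reagents that add atoms: none
Why: Decarboxylative asymmetric allylic alkylation (Tsuji–Trost type): ionisation and loss of CO2 give a π-allylpalladium enolate that recombines at carbon, and the electron-poor chiral P,N-ligand selects the enolate face and so sets the quaternary center (the future C6) next to the gem-dimethyl carbon.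

Step 4
Reactants: 8 (6S)-6-allyl-6-[2-(tert-butyldimethylsilyloxy)ethyl]-3-ethoxy-5,5-dimethylcyclohex-2-en-1-one
Product: 10 (6S)-6-[2-(tert-butyldimethylsilyloxy)ethyl]-3-ethoxy-6-(3-hydroxypropyl)-5,5-dimethylcyclohex-2-en-1-one, via B-alkyl-9-borabicyclononane 9 (not isolated)
Conditions: 9-BBN, THF, 0 °C to rt; then NaOH, H2O2, 0 °C
Reagents that add atoms: hydrogen peroxide, OO
Why: Anti-Markovnikov hydroboration–oxidation: 9-BBN should add only to the terminal alkene and leave the push–pull alkene and the hindered carbonyl of the vinylogous ester alone.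

Step 5
Reactants: 10 (6S)-6-[2-(tert-butyldimethylsilyloxy)ethyl]-3-ethoxy-6-(3-hydroxypropyl)-5,5-dimethylcyclohex-2-en-1-one
Product: 11 3-[(1S)-1-[2-(tert-butyldimethylsilyloxy)ethyl]-4-ethoxy-6,6-dimethyl-2-oxocyclohex-3-en-1-yl]propanal
Conditions: Dess–Martin periodinane, CH2Cl2, rt
Reagents that add atoms: none
Why: Dess–Martin oxidation of the primary alcohol should stop at the aldehyde and tolerate the silyl ether and the vinylogous ester.

Step 6
Reactants: 11 3-[(1S)-1-[2-(tert-butyldimethylsilyloxy)ethyl]-4-ethoxy-6,6-dimethyl-2-oxocyclohex-3-en-1-yl]propanal; 12 chloroiodomethane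
Product: 14 (6S)-6-[4-chloro-3-(tert-butyldimethylsilyloxy)butyl]-6-[2-(tert-butyldimethylsilyloxy)ethyl]-3-ethoxy-5,5-dimethylcyclohex-2-en-1-one (both epimers at the silyloxy carbon), via lithium chlorohydrin alkoxide 13 (not isolated)
Conditions: 12, MeLi·LiBr, THF, −78 °C; then TBSOTf, −78 °C
Reagents that add atoms: tert-butyldimethylsilyl trifluoromethanesulfonate, CC(C)(C)[Si](C)(C)OS(=O)(=O)C(F)(F)F
Why: Carbenoid addition: chloromethyllithium made by iodine–lithium exchange in the presence of the aldehyde adds to it much faster than to the hindered vinylogous ester, and silylation at −78 °C traps the alkoxide before it can close to the epoxide; the new carbinol center is formed unselectively and becomes the ketone carbon in step 10.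

Step 7
Reactants: 14 (6S)-6-[4-chloro-3-(tert-butyldimethylsilyloxy)butyl]-6-[2-(tert-butyldimethylsilyloxy)ethyl]-3-ethoxy-5,5-dimethylcyclohex-2-en-1-one
Product: 16 (2S)-2-[4-chloro-3-(tert-butyldimethylsilyloxy)butyl]-2-[2-(tert-butyldimethylsilyloxy)ethyl]-5-ethoxy-3,3-dimethylcyclohex-4-en-1-one, via lithium dienolate 15 (not isolated)
Conditions: LiN(i-Pr)2, THF, −78 to −40 °C; then t-BuCO2H, −78 °C (inverse addition); cold neutral work-up, used crude
Reagents that add atoms: none
Why: Proposed new method: with the α′-carbon quaternary, the amide base can only remove a γ-hydrogen (ring C4) and gives the extended dienolate 15, and a bulky carboxylic acid at −78 °C should protonate the unhindered α-carbon (ring C2) rather than the neopentyl γ-carbon flanked by the gem-dimethyl group, so the enol ether moves out of conjugation to C4=C5 under kinetic control, while γ-protonation only returns 14 for recycling; the closest known reaction type is the deconjugation of enones and enoates by kinetic α-protonation of their extended enolates.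

Step 8
Reactants: 16 (2S)-2-[4-chloro-3-(tert-butyldimethylsilyloxy)butyl]-2-[2-(tert-butyldimethylsilyloxy)ethyl]-5-ethoxy-3,3-dimethylcyclohex-4-en-1-one
Product: 17 (1R)-1-[4-chloro-3-(tert-butyldimethylsilyloxy)butyl]-1-[2-(tert-butyldimethylsilyloxy)ethyl]-4-ethoxy-6,6-dimethyl-2-methylidenecyclohex-4-ene
Conditions: Cp2Ti(μ-CH2)(μ-Cl)AlMe2, pyridine, THF–toluene, −40 to 0 °C
Reagents that add atoms: Tebbe reagent Cp2Ti(μ-CH2)(μ-Cl)AlMe2, C[Al-]1(C)C[Ti]([Cl+]1)(C1C=CC=C1)C1C=CC=C1
Why: Tebbe methylenation: the non-basic titanium methylidene should convert the hindered, easily enolised ketone into the methylidene through an oxatitanacyclobutane without moving the enol ether back into conjugation.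

Step 9
Reactants: 17 (1R)-1-[4-chloro-3-(tert-butyldimethylsilyloxy)butyl]-1-[2-(tert-butyldimethylsilyloxy)ethyl]-4-ethoxy-6,6-dimethyl-2-methylidenecyclohex-4-ene
Product: 18 1-chloro-4-[(1R)-4-ethoxy-1-(2-hydroxyethyl)-6,6-dimethyl-2-methylidenecyclohex-4-en-1-yl]butan-2-ol
Conditions: Bu4NF, AcOH (1:1), THF, 0 °C to rt
Reagents that add atoms: none
Why: Fluoride desilylation of both silyl ethers; the acetic acid buffer should keep the chlorohydrin from closing to an epoxide and is too weak to hydrolyse the enol ether.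

Step 10
Reactants: 18 1-chloro-4-[(1R)-4-ethoxy-1-(2-hydroxyethyl)-6,6-dimethyl-2-methylidenecyclohex-4-en-1-yl]butan-2-ol
Product: 19 2-[(1R)-1-(4-chloro-3-oxobutyl)-4-ethoxy-6,6-dimethyl-2-methylidenecyclohex-4-en-1-yl]acetaldehyde
Conditions: Dess–Martin periodinane, pyridine, CH2Cl2, 0 °C to rt; used at once
Reagents that add atoms: none
Why: Double Dess–Martin oxidation should turn the primary alcohol into the aldehyde and the chlorohydrin into the chloromethyl ketone, with the pyridine buffer protecting the enol ether and both epimers of 18 converging on one compound.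

Step 11
Reactants: 19 2-[(1R)-1-(4-chloro-3-oxobutyl)-4-ethoxy-6,6-dimethyl-2-methylidenecyclohex-4-en-1-yl]acetaldehyde
Product: 20 (6R,9S)-9-(chloromethyl)-3-ethoxy-9-hydroxy-1,1-dimethyl-5-methylidenespiro[5.5]undec-2-en-8-one
Conditions: (5aS,10bR)-2-(pentafluorophenyl)-5a,10b-dihydro-4H,6H-indeno[2,1-b][1,2,4]triazolo[4,3-d][1,4]oxazin-2-ium tetrafluoroborate (10 mol %), Et3N (20 mol %), toluene, rt
Reagents that add atoms: none
Why: The triazolylidene adds to the aldehyde carbon C8, proton transfer gives the Breslow intermediate (an acyl anion equivalent), its enaminol carbon attacks the chloromethyl ketone carbon C9, and proton transfer with loss of the carbene releases the acyloin. The closest known reaction type is the N-heterocyclic-carbene-catalysed intramolecular crossed aldehyde–ketone benzoin cyclisation to six-membered tertiary α-ketols. Ring B closes in the 6-exo-trig mode, the C9=O bond lying outside the ring that is formed. The new stereocenter C9 is set by the chiral aminoindanol-derived triazolium, which selects the ketone face that is attacked (catalyst control), and the product carries CH2Cl equatorial and the hydroxyl axial on ring B. The step needs carbonyl addition to win over alkylation of the carbene or of the Breslow intermediate by the CH2Cl carbon and over base-induced aldol closure to five-membered rings: the six-membered addition is intramolecular, the displacement would need a seven-membered ring or a bimolecular event at low carbene concentration, the amine base is weak and substoichiometric, and the aldehyde α-carbon C7 is neopentyl. The enol ether and the methylidene of ring A are inert to carbene and base.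

Step 12
Reactants: 20 (6R,9S)-9-(chloromethyl)-3-ethoxy-9-hydroxy-1,1-dimethyl-5-methylidenespiro[5.5]undec-2-en-8-one
Product: 21 (2R,6R,9S)-2-bromo-9-(chloromethyl)-9-hydroxy-1,1-dimethyl-5-methylidenespiro[5.5]undecane-3,8-dione
Conditions: NBS, NaHCO3 (cat.), THF–H2O, −20 °C
Reagents that add atoms: N-bromosuccinimide, O=C1CCC(=O)N1Br; water, O
Why: Electrophilic α-bromination of an enol ether with hydrolysis of the oxocarbenium ion: only the enol ether reacts at this temperature, and bromine should enter C2 anti to the axial C11 methylene, because ring A keeps C11 axial and C7 equatorial so that the C5 methylidene faces trigonal C8 and not an axial C10–H, which gives the equatorial bromide cis to C7.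

Step 13
Reactants: 21 (2R,6R,9S)-2-bromo-9-(chloromethyl)-9-hydroxy-1,1-dimethyl-5-methylidenespiro[5.5]undecane-3,8-dione
Product: 22 (2R,3S,6R,9S)-2-bromo-9-(chloromethyl)-3,9-dihydroxy-1,1-dimethyl-5-methylidenespiro[5.5]undecan-8-one
Conditions: LiBH(s-Bu)3, THF, −78 °C; then AcOH, −78 °C
Reagents that add atoms: none
Why: Hydride reduction with a bulky borohydride: the α-bromo ketone C3 is activated and far less hindered than C8 (flanked by fully substituted C9 and neopentyl C7), and equatorial attack, forced by the axial C1 methyl, should give the axial alcohol cis to the equatorial bromine.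

Compound list
1 | 3-ethoxy-5,5-dimethylcyclohex-2-en-1-one | CCOC1=CC(=O)CC(C)(C)C1 | starting material
2 | tert-butyl(2-iodoethoxy)dimethylsilane | CC(C)(C)[Si](C)(C)OCCI | starting material
3 | lithium 5-ethoxy-3,3-dimethylcyclohexa-1,5-dien-1-olate (α′-enolate of 1) | [Li+].[O-]C1=CC(C)(C)CC(OCC)=C1 | intermediate
4 | rac-6-[2-(tert-butyldimethylsilyloxy)ethyl]-3-ethoxy-5,5-dimethylcyclohex-2-en-1-one | CCOC1=CC(=O)C(CCO[Si](C)(C)C(C)(C)C)C(C)(C)C1 | intermediate
5 | allyl chloroformate | C=CCOC(=O)Cl | starting material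
6 | lithium 2-[2-(tert-butyldimethylsilyloxy)ethyl]-5-ethoxy-3,3-dimethylcyclohexa-1,5-dien-1-olate (enolate of 4) | [Li+].[O-]C1=C(CCO[Si](C)(C)C(C)(C)C)C(C)(C)CC(OCC)=C1 | intermediate
7 | allyl 2-[2-(tert-butyldimethylsilyloxy)ethyl]-5-ethoxy-3,3-dimethylcyclohexa-1,5-dien-1-yl carbonate | C=CCOC(=O)OC1=C(CCO[Si](C)(C)C(C)(C)C)C(C)(C)CC(OCC)=C1 | intermediate
8 | (6S)-6-allyl-6-[2-(tert-butyldimethylsilyloxy)ethyl]-3-ethoxy-5,5-dimethylcyclohex-2-en-1-one | O=C1C=C(OCC)CC(C)(C)[C@@]1(CCO[Si](C)(C)C(C)(C)C)CC=C | intermediate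
9 | B-alkyl-9-borabicyclo[3.3.1]nonane from 8 (boron on the terminal carbon of the former allyl group) | O=C1C=C(OCC)CC(C)(C)[C@@]1(CCO[Si](C)(C)C(C)(C)C)CCCB1C2CCCC1CCC2 | intermediate
10 | (6S)-6-[2-(tert-butyldimethylsilyloxy)ethyl]-3-ethoxy-6-(3-hydroxypropyl)-5,5-dimethylcyclohex-2-en-1-one | O=C1C=C(OCC)CC(C)(C)[C@@]1(CCO[Si](C)(C)C(C)(C)C)CCCO | intermediate
11 | 3-[(1S)-1-[2-(tert-butyldimethylsilyloxy)ethyl]-4-ethoxy-6,6-dimethyl-2-oxocyclohex-3-en-1-yl]propanal | O=C1C=C(OCC)CC(C)(C)[C@@]1(CCO[Si](C)(C)C(C)(C)C)CCC=O | intermediate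
12 | chloroiodomethane | ClCI | starting material
13 | lithium alkoxide of the chlorohydrin formed from 11 (both epimers) | O=C1C=C(OCC)CC(C)(C)[C@@]1(CCO[Si](C)(C)C(C)(C)C)CCC([O-])CCl.[Li+] | intermediate
14 | (6S)-6-[4-chloro-3-(tert-butyldimethylsilyloxy)butyl]-6-[2-(tert-butyldimethylsilyloxy)ethyl]-3-ethoxy-5,5-dimethylcyclohex-2-en-1-one (both epimers at the silyloxy carbon) | O=C1C=C(OCC)CC(C)(C)[C@@]1(CCO[Si](C)(C)C(C)(C)C)CCC(O[Si](C)(C)C(C)(C)C)CCl | intermediate
15 | lithium dienolate of 14 (extended, γ-deprotonated) | [Li+].[O-]C1=CC(OCC)=CC(C)(C)[C@@]1(CCO[Si](C)(C)C(C)(C)C)CCC(O[Si](C)(C)C(C)(C)C)CCl | intermediate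
16 | (2S)-2-[4-chloro-3-(tert-butyldimethylsilyloxy)butyl]-2-[2-(tert-butyldimethylsilyloxy)ethyl]-5-ethoxy-3,3-dimethylcyclohex-4-en-1-one | O=C1CC(OCC)=CC(C)(C)[C@@]1(CCO[Si](C)(C)C(C)(C)C)CCC(O[Si](C)(C)C(C)(C)C)CCl | intermediate
17 | (1R)-1-[4-chloro-3-(tert-butyldimethylsilyloxy)butyl]-1-[2-(tert-butyldimethylsilyloxy)ethyl]-4-ethoxy-6,6-dimethyl-2-methylidenecyclohex-4-ene | C=C1CC(OCC)=CC(C)(C)[C@@]1(CCO[Si](C)(C)C(C)(C)C)CCC(O[Si](C)(C)C(C)(C)C)CCl | intermediate
18 | 1-chloro-4-[(1R)-4-ethoxy-1-(2-hydroxyethyl)-6,6-dimethyl-2-methylidenecyclohex-4-en-1-yl]butan-2-ol (both carbinol epimers) | C=C1CC(OCC)=CC(C)(C)[C@@]1(CCO)CCC(O)CCl | intermediate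
19 | 2-[(1R)-1-(4-chloro-3-oxobutyl)-4-ethoxy-6,6-dimethyl-2-methylidenecyclohex-4-en-1-yl]acetaldehyde | C=C1CC(OCC)=CC(C)(C)[C@@]1(CC=O)CCC(=O)CCl | intermediate
20 | (6R,9S)-9-(chloromethyl)-3-ethoxy-9-hydroxy-1,1-dimethyl-5-methylidenespiro[5.5]undec-2-en-8-one | C=C1CC(OCC)=CC(C)(C)[C@@]12CC[C@@](O)(CCl)C(=O)C2 | intermediate
21 | (2R,6R,9S)-2-bromo-9-(chloromethyl)-9-hydroxy-1,1-dimethyl-5-methylidenespiro[5.5]undecane-3,8-dione | C=C1CC(=O)[C@H](Br)C(C)(C)[C@@]12CC[C@@](O)(CCl)C(=O)C2 | intermediate
22 | (2R,3S,6R,9S)-2-bromo-9-(chloromethyl)-3,9-dihydroxy-1,1-dimethyl-5-methylidenespiro[5.5]undecan-8-one | C=C1C[C@H](O)[C@H](Br)C(C)(C)[C@@]12CC[C@@](O)(CCl)C(=O)C2 | target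

Total step count: 13. Longest linear sequence: 13 steps (from 1).

Steps most likely to fail

Step 7 (Proposed new method). The dienolate may be protonated at the γ-carbon, or the product may slip back into conjugation on work-up; either returns 14 and leaves no regiodefined enol ether. The fallback uses known chemistry, sets out from 14 and comes back at 17. The dienolate of 14 is brominated with NBS at the γ-carbon, where soft electrophiles attack vinylogous-ester dienolates, to give the 4-bromo vinylogous ester F1. Tebbe methylenation of the carbonyl gives the bromo dienol ether F2. Kinetic hydrolysis of the dienol ether (oxalic acid, wet THF, 0 °C; α-protonation) gives the methylidene α-bromo ketone F3 as a mixture of bromide epimers. Reductive enolate formation with activated zinc, regiospecific at the bromine-bearing carbon, and O-ethylation with Et3OBF4 in the presence of HMPA then give 17.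

Step 11 (key step). The carbene may be alkylated by the chloromethyl ketone and the catalyst lost, or the ketone face may be selected poorly. The fallback removes the alkylating carbon before the ring closure, sets out from 19 and comes back at 22. Displacement of chloride with CsOAc in DMF gives the acetoxymethyl keto-aldehyde F4. The same carbene-catalysed benzoin cyclisation gives the acetoxymethyl ketol F5. NBS in wet THF gives the bromo diketone F6, and LiBH(s-Bu)3 gives the bromohydrin acetate F7. Methanolysis (K2CO3, MeOH, 0 °C) gives the triol F8, and an Appel reaction selective for the primary alcohol (PPh3, CCl4, pyridine) gives 22.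

Step 12. Bromine may be delivered to C2 with poor facial selectivity, or the methylidene may be brominated in competition. The fallback replaces kinetic by thermodynamic control, sets out from 21 obtained as a C2 epimer mixture and comes back at 21 (no new compound, F0). Acid-catalysed enolisation towards C2 (HBr, 5 mol %, AcOH, 0 °C, short contact to avoid conjugation of the methylidene) should equilibrate the mixture to the equatorial bromide, which the conformational lock of ring A by trigonal C8 favours.

Further compounds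
F1 | step 7 | (6S)-4-bromo-6-[4-chloro-3-(tert-butyldimethylsilyloxy)butyl]-6-[2-(tert-butyldimethylsilyloxy)ethyl]-3-ethoxy-5,5-dimethylcyclohex-2-en-1-one (bromide epimers) | O=C1C=C(OCC)C(Br)C(C)(C)[C@@]1(CCO[Si](C)(C)C(C)(C)C)CCC(O[Si](C)(C)C(C)(C)C)CCl
F2 | step 7 | 5-bromo-4-ethoxy-6,6-dimethyl-3-methylidenecyclohex-1-ene carrying the two silyloxyalkyl arms of 14 on the quaternary carbon (bromo dienol ether) | C=C1C=C(OCC)C(Br)C(C)(C)[C@@]1(CCO[Si](C)(C)C(C)(C)C)CCC(O[Si](C)(C)C(C)(C)C)CCl
F3 | step 7 | 2-bromo-3,3-dimethyl-5-methylidenecyclohexan-1-one carrying the two silyloxyalkyl arms of 14 on C4 (bromide epimers) | C=C1CC(=O)C(Br)C(C)(C)[C@@]1(CCO[Si](C)(C)C(C)(C)C)CCC(O[Si](C)(C)C(C)(C)C)CCl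
F4 | step 11 | 4-[(1R)-4-ethoxy-6,6-dimethyl-2-methylidene-1-(2-oxoethyl)cyclohex-4-en-1-yl]-2-oxobutyl acetate | C=C1CC(OCC)=CC(C)(C)[C@@]1(CC=O)CCC(=O)COC(C)=O
F5 | step 11 | acetoxymethyl analogue of 20 (CH2OAc in place of CH2Cl, same configuration) | C=C1CC(OCC)=CC(C)(C)[C@@]12CC[C@@](O)(COC(C)=O)C(=O)C2
F6 | step 11 | acetoxymethyl analogue of 21 | C=C1CC(=O)[C@H](Br)C(C)(C)[C@@]12CC[C@@](O)(COC(C)=O)C(=O)C2
F7 | step 11 | acetoxymethyl analogue of 22 | C=C1C[C@H](O)[C@H](Br)C(C)(C)[C@@]12CC[C@@](O)(COC(C)=O)C(=O)C2
F8 | step 11 | hydroxymethyl analogue of 22 (triol) | C=C1C[C@H](O)[C@H](Br)C(C)(C)[C@@]12CC[C@@](O)(CO)C(=O)C2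
F0 | step 12 | none | none
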